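The data are simulated for substances that don't exist; noise was put on by code.

Start at the end.

| setting | west | alder | elm | maple |
|---|---|---|---|---|
| starting material | 0.10 M | 0.10 M | 0.10 M | 0.10 M |
| second substrate | 0.075 M | 0.0500 M | 0.0500 M | 0.0500 M |
| reagent | 0.15 M | 0.150 M | 0.150 M | 0.150 M |
| free catalyst | 50 µM | 50 µM | 50 µM | 50 µM |
| temperature | 55 °C | 55 °C | 70 °C | 40 °C |
| remark | run made earlier |  |  |  |
| time |  | 40 min | 40 min | 40 min |
west run (percent of the starting material charged)

| time / min | target / % |
|---|---|
| 0.417 | 0.9 |
| 1.33 | 3.2 |
| 2.50 | 5.6 |
| 3.00 | 6.5 |
| 5.00 | 10.1 |
| 6.00 | 13.0 |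
| 8.00 | 16.0 |

(standard deviation of a reading: 0.3 percentage points)
- the flask with the highest amount of target, in percent of the starting material charged ("all alike" if they lie within 1.5 percentage points) (alder / elm / maple / all alike)
- final target, as a percentage of the starting material charged, in alder
- final target, as a percentage of the starting material charged, in elm
- final target, as a percentage of the starting material charged, in maple
- the numbers in the tables scatter by 0.3 percentage points (one standard deviation)
- the earlier runs do not show what temperature does; that part of a forecast is a guess
- a reading or a percentage of target counts all its forms, free or not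

Where must alder stop, given time enough?

I can name two candidates. Target is counted against the starting material, so the whole charge is one ceiling. But alder holds second substrate at half that charge and reagent at 1.50 times it, so if each target took up one second substrate, target would stop at that half. The west run ends at 16.0 %, which shows neither stop, so I keep both open.

How fast is the ceiling approached?

West's last reading, 16.0 % at 8.00 min, gives 0.0218 min⁻¹. This is the clearing constant, the fraction of the still unturned charge that becomes target each minute. Calling it a pseudo-first-order constant is my assumption, not something the readings prove.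

West holds more second substrate than alder. Why may you carry the constant over?

I cannot show that I may, since one run has one charge. I assume the constant stays the same, and that is the weak point. Over 40 min it gives alder 58.2 %, which lies above the half, so my reckoning for alder runs from that half up to this figure.

And the other baths?

That part is a guess, because west shows nothing of temperature. I multiply the constant by 2 for elm and divide it by 2 for maple, which gives elm 82.5 % and maple 35.3 %. Elm then comes out highest, if no cap intervenes.

The forecast, reasoning that “The second substrate probably limits the yield”, names elm and gives alder 33 %, elm 45 % and maple 15 %, each below my figures.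

Alder gives 51.2 %, elm 57.1 % and maple 26.3 %, so elm stands highest. At 40.0 min, alder still holds 60 % of its second substrate. At 20.0 min the clearing constant gives alder 35.3 % and the flask holds 34.7 %; at 40.0 min the constant stands 7 percentage points above the flask.

    starting material + free catalyst ⇌ catalyst intermediate A (K = 2600 M⁻¹, k = 7.20 M⁻¹ s⁻¹, Ea = 58.0 kJ mol⁻¹, ΔH = 4.00 kJ mol⁻¹)
    reagent + catalyst intermediate A → free catalyst + target (k = 4.50 M⁻¹ s⁻¹, Ea = 59.0 kJ mol⁻¹)
    second substrate + free catalyst ⇌ catalyst intermediate B (K = 12.0 M⁻¹, k = 190 M⁻¹ s⁻¹, Ea = 45.0 kJ mol⁻¹, ΔH = −36.0 kJ mol⁻¹)
    reagent + catalyst intermediate B → free catalyst + second product (k = 5.50 M⁻¹ s⁻¹, Ea = 43.0 kJ mol⁻¹)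
    2 starting material → self-condensation product (k = 7.70 × 10⁻⁴ M⁻¹ s⁻¹, Ea = 83.0 kJ mol⁻¹)
    crystals ⇌ target, rate k6*(cs6 - [target]) while solid is left; crystals form when [target] > cs6 (solubility = 35.0 mM, k = 0.00280 s⁻¹)
    (constants at 40 °C)

Now take a flask like elm kept at 55 °C. Its bath is west's 55 °C, but its second substrate stands at 0.0500 M against west's 0.075 M, so carrying the clearing constant over remains my assumption; it gives 58.2 % at 40.0 min. The computed result for this flask is 51.2 %, which is 7 points below the reckoning.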